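**Numbering used throughout:** 1 (+)-catechin; 2 tetra-O-benzylcatechin; 3 its 8-bromide; 4 penta-O-benzyl-8-bromocatechin; 5 2,3,4-trihydroxybenzaldehyde; 6 3,4-bis(benzyloxy)-2-hydroxybenzaldehyde; 7 its 2-O-allyl ether; 8 8-lithio-penta-O-benzylcatechin; 9 diaryl carbinol; 10 diaryl ketone; 11 1,1-diarylethene (O-allyl); 12 free phenol; 13 caffeic acid; 14 benzyl ester dibenzyl ether; 15 allylic alcohol; 16 allylic methyl carbonate; 17 lithium phenoxide of 12; 18 metathesis precursor; 19 4-aryl flav-3-ene; 20 C3 alkylborane; 21 nona-O-benzyl ether of the target; 22 target.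

## Analysis of the target

Compound 22 is a 4→8 linked biflavanoid. Its upper unit is a 7,8,3′,4′-tetrahydroxyflavan-3-ol whose ring A is a 1,2,3-trioxygenated benzene without an oxygen at C5, and C4 of this unit is bonded to C8 of a lower (+)-catechin unit. There are five stereocentres. C2 and C3 of the lower unit are those of (2R,3S)-catechin. Ring C of the upper unit carries three contiguous centres, (2R,3S,4S): the ring B aryl group on C2 and the catechinyl group on C4 are cis to each other and the C3 hydroxyl is trans to both, so all three substituents are equatorial. The molecule has nine phenolic hydroxyls that oxidise in air, a C4–C8 bond and a C2–O1 bond that are both benzylic and acid-labile, and slow rotation about the C4–C8 bond. The difficulty lies in the upper unit: no cheap enantiopure flavan with this ring A exists, so its three centres must be made, and the C4–C8 bond joins a secondary carbon to an arene carbon flanked by two oxygens, with catechin C6 as a competing site. The strategy rests on the position of C3 and C4 of the upper ring C between C2 (bearing O1 and ring B) and the ring A carbon C4a. If C3 and C4 form an alkene, C2 is the only stereocentre of the upper unit, the C3=C4 bond can be closed by olefin metathesis from a vinyl group on C2 and a 1-arylvinyl group on C4a, and syn addition of hydrogen to C4 and hydroxyl to C3 from the face away from the C2 aryl group gives the relative configuration of 22.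

## Retrosynthetic reasoning

**22 to 21.** The nine phenolic and alcoholic O–benzyl bonds are cut last. Benzyl ethers are the only protecting group in the late intermediates, they survive organolithium, titanium, iridium, ruthenium and boron reagents, and they leave under neutral hydrogenolysis, which the acid-labile interflavan bond and the oxidisable free phenols require.

**21 to 19.** The C3–O bond and the C4–H bond are removed together, which is a retro-hydroboration–oxidation of the C3=C4 alkene of 19. This is the place to cut because it reduces three ring C stereocentres to one. The forward reaction has to place boron on C3 (C4 carries two aryl groups) and deliver boron and hydrogen to the face opposite the C2 aryl group, which gives C3–OH trans to that aryl and the C4 catechinyl group cis to it.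

**19 to 18.** The C3=C4 double bond is cut into two terminal alkenes, the vinyl group on C2 and the 1-(catechinyl)vinyl group on ring A of 18. Cutting here means the hindered bond between C4 and catechin C8 is already present as an sp2–sp2 bond that carbonyl chemistry can make, and the ring closure itself creates no stereocentre. The forward metathesis must close a six-membered ring onto a 1,1-diarylethene without disturbing C2.

**18 to 12 and 16.** The allylic C2–O1 bond is cut. An asymmetric allylic etherification of the phenol 12 with the linear carbonate 16 makes this bond at the substituted allyl terminus and sets C2 by catalyst control. Placing this step directly before the metathesis keeps the ionisable allylic–benzylic ether centre away from organolithium, oxidising and titanium reagents.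

**12 to 11 to 10 to 9.** The phenol of 12 is traced to its allyl ether 11, the only ring A protecting group that is orthogonal to benzyl and removable under neutral conditions next to the acid-sensitive 1,1-diarylethene. The terminal methylene of 11 is cut back to the ketone 10 (carbonyl methylenation), and 10 to the carbinol 9 (oxidation). The carbinol stereocentre of 9 is not controlled because it is destroyed.

**9 to 4 (through 8) and 7.** The bond between catechin C8 and the future C4 is cut. An aryllithium 8 adding to the aldehyde 7 makes this hindered bond under kinetic control, and the position of the bromine in 4 fixes the C8 regiochemistry, so C6 cannot compete.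

**4 to 3 to 2 to 1; 7 to 6 to 5; 16 to 15 to 14 to 13.** The bromide 4 comes from 1 by phenol benzylation, C8 bromination and benzylation of the C3 hydroxyl. The aldehyde 7 comes from 5 by benzylation of the two non-chelated phenols and allylation of the chelated one. The carbonate 16 comes from 13 by perbenzylation, ester reduction and carbonate formation. Both lower-unit stereocentres come unchanged from 1.

## Alternatives that were turned down

**Alternative 1:** The disconnection is the aryl–oxygen bond O1–C8a. In the forward direction the open-chain bromo alcohol A2, which already carries C2–OH, a silylated C3 oxygen and the C4 diarylmethine, would be cyclised with CuI, 3,4,7,8-tetramethyl-1,10-phenanthroline and Cs2CO3 to the chroman A1. In its favour, all three ring C centres are fixed before closure and the cyclisation touches none of them. On stereochemical certainty at the end of the route it is stronger than the chosen plan, which depends on the facial selectivity of one addition to a hindered alkene. Against it: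
- A2 contains a stereotriad that must be built in an open chain around a diarylmethine bearing a doubly ortho-oxygenated aryl group, which means three separate selectivity problems with no ring to relay them.
- The aryl bromide of A2 is electron-rich and flanked by a benzyloxy group and the branched C4, the least favourable case for copper-mediated etherification.
- Under hot carbonate base the silyl group can migrate from the C3 oxygen to the C2 alkoxide, after which the wrong oxygen closes a five-membered ring.

The chosen route needs one catalyst-set stereocentre and lets the ring pass it on to C3 and C4, with fewer steps to its precursor 18.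

**Alternative 2:** The disconnection is O1–C8a with C2 at the lactone oxidation level. Buffered m-chloroperbenzoic acid would insert oxygen between the carbonyl carbon and the aryl carbon of the 3-(catechinyl)indan-1-one A4 and give the dihydrocoumarin A3. In its favour, the migrating group is unambiguous (the electron-rich aryl carbon rather than the methylene), migration does not involve C4, and C4 would be set early. On the predictability of the ring-forming step it is at least as strong as a metathesis onto a hindered alkene. Against it: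
- A peracid is applied to a substrate with two very electron-rich benzyloxyarenes, and the aryl ketone itself is deactivated towards peracid addition.
- A3 still lacks the C3 hydroxyl and the whole ring B. α-Hydroxylation, aryl addition to the lactone carbonyl and reductive removal of the anomeric oxygen would be needed, and hydride delivery to a C2 cation anti to the C3 oxygen would be expected to give the 2,3-cis series, not the 2,3-trans arrangement of 22.
- Enantiocontrol at C3 of A4 would require asymmetric addition of a doubly ortho-substituted aryl nucleophile.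

The chosen route brings ring B and C2 into ring C in the closure itself and needs two steps after the key step.

**Alternative 3:** The disconnections are C3–C4 and O1–C2. The ortho-quinone methide A7, generated from the (2-hydroxyaryl)(catechinyl)carbinol A6, would be attacked at C4 by the diarylprolinol silyl ether enamine of benzyloxyacetaldehyde A8, and the phenol would then close on the aldehyde to give the lactol A5. In its favour, it is the most convergent of the four: two ring C bonds and the C3 and C4 centres form in one catalytic step, the C3 oxygen is already in place, and A6 is reached in fewer steps than 18. On these points it is stronger than the chosen route. Against it: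
- The electrophilic carbon of A7 carries the doubly ortho-substituted catechinyl group, so the enamine must attack a hindered, strongly donor-stabilised quinone methide, and the chiral catechin unit makes one catalyst enantiomer a mismatched case.
- A5 has no ring B. Introducing the C2 aryl group and fixing C2 trans to the C3 oxygen would take several further steps, with the last stereocentre set by a ring opening and reclosure or by an anomeric reduction whose outcome is not secured.

The chosen route offers the complete carbon skeleton at the key step and a single, substrate-controlled stereochemical event after it.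

Key step: step 14

**Remarks on the chemistry.**
- Upper-unit atoms carry flavan numbers; lower-unit positions are called catechin C8 and so on.
- The sense of induction in step 13 is assumed to follow the usual behaviour of this iridium–phosphoramidite family, in which the (Ra,Rc,Rc) ligand leads to (R)-1-arylallyl aryl ethers, so the (Sa,Sc,Sc) ligand is specified for the (S)-ether 18. If a model phenol shows the opposite sense, the antipodal ligand is used and nothing else changes.
- Compound 9 is carried as both carbinol epimers because that centre is removed in step 7.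

## Route

Step 1
Reactants: 1 (+)-catechin
Product: 2 5,7,3′,4′-tetra-O-benzyl-(+)-catechin
Conditions: BnBr (4.4 equiv), K2CO3, DMF, 0 °C → rt, N2
Reagents that add atoms: benzyl bromide, BrCc1ccccc1
Why: Williamson etherification; K2CO3 deprotonates the four phenols but not the C3 alcohol, and capping the 4′-phenol early removes the pathway for base-induced epimerisation at C2.

Step 2
Reactants: 2 5,7,3′,4′-tetra-O-benzyl-(+)-catechin
Product: 3 8-bromo-5,7,3′,4′-tetra-O-benzyl-(+)-catechin
Conditions: NBS (1.0 equiv), CH2Cl2, −78 °C → rt, dark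
Reagents that add atoms: N-bromosuccinimide, O=C1CCC(=O)N1Br
Why: Electrophilic aromatic bromination of the trioxygenated ring A; C8, between the ring oxygen and one benzyloxy group, is less hindered than C6 between two benzyloxy groups, so monobromination should take place at C8.

Step 3
Reactants: 3 8-bromo-5,7,3′,4′-tetra-O-benzyl-(+)-catechin
Product: 4 8-bromo-3,5,7,3′,4′-penta-O-benzyl-(+)-catechin
Conditions: NaH, BnBr, DMF, 0 °C → rt
Reagents that add atoms: benzyl bromide, BrCc1ccccc1
Why: Williamson etherification of the secondary alkoxide; it removes the only acidic proton before the lithiation and the C2 and C3 centres are not involved.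

Step 4
Reactants: 5 2,3,4-trihydroxybenzaldehyde
Product: 6 3,4-bis(benzyloxy)-2-hydroxybenzaldehyde
Conditions: BnBr (2.05 equiv), K2CO3 (2.2 equiv), DMF, rt
Reagents that add atoms: benzyl bromide, BrCc1ccccc1
Why: Selective Williamson etherification; the 2-hydroxyl is held in a hydrogen bond to the formyl oxygen and is the least nucleophilic, so with two equivalents of halide the 4- and 3-hydroxyls should react first.

Step 5
Reactants: 6 3,4-bis(benzyloxy)-2-hydroxybenzaldehyde
Product: 7 2-(allyloxy)-3,4-bis(benzyloxy)benzaldehyde
Conditions: allyl bromide, K2CO3, DMF, 60 °C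
Reagents that add atoms: allyl bromide, C=CCBr
Why: Williamson etherification of the chelated phenol under slightly forcing conditions; the allyl group is orthogonal to benzyl and is later removed under neutral conditions.

Step 6
Reactants: 4 8-bromo-3,5,7,3′,4′-penta-O-benzyl-(+)-catechin; 7 2-(allyloxy)-3,4-bis(benzyloxy)benzaldehyde
Product: 9 [2-(allyloxy)-3,4-bis(benzyloxy)phenyl](penta-O-benzylcatechin-8-yl)methanol as both carbinol epimers, via 8-lithio-penta-O-benzylcatechin 8 (not isolated)
Conditions: 4, n-BuLi (1.05 equiv), THF, −78 °C; then 7, −78 → −40 °C; then H2O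
Reagents that add atoms: none
Why: Bromine–lithium exchange is faster than benzylic deprotonation at −78 °C and gives an aryllithium stabilised by its two ortho oxygens; 1,2-addition to the non-enolisable aldehyde forms the bond between catechin C8 and the future C4, and the uncontrolled carbinol centre is removed in step 7.

Step 7
Reactants: 9 [2-(allyloxy)-3,4-bis(benzyloxy)phenyl](penta-O-benzylcatechin-8-yl)methanol
Product: 10 [2-(allyloxy)-3,4-bis(benzyloxy)phenyl](penta-O-benzylcatechin-8-yl)methanone
Conditions: Dess–Martin periodinane (1.5 equiv), pyridine, CH2Cl2, 0 °C → rt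
Reagents that add atoms: none
Why: Dess–Martin oxidation of a secondary benzylic alcohol; the pyridine buffer prevents acid ionisation of the electron-rich diaryl carbinol, and both epimers converge on one ketone.

Step 8
Reactants: 10 [2-(allyloxy)-3,4-bis(benzyloxy)phenyl](penta-O-benzylcatechin-8-yl)methanone
Product: 11 8-{1-[2-(allyloxy)-3,4-bis(benzyloxy)phenyl]vinyl}-3,5,7,3′,4′-penta-O-benzylcatechin
Conditions: Cp2TiMe2 (3 equiv), toluene/THF, 75 °C, dark
Reagents that add atoms: dimethyltitanocene Cp2TiMe2, [CH3-].[CH3-].[Ti+4].c1cc[cH-]c1.c1cc[cH-]c1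
Why: Petasis methylenation; thermolysis gives Cp2Ti=CH2, which adds across the carbonyl and cycloreverts with formation of a strong Ti=O bond, a non-basic process that suits hindered, electron-rich diaryl ketones and leaves allyl and benzyl ethers alone.

Step 9
Reactants: 11 8-{1-[2-(allyloxy)-3,4-bis(benzyloxy)phenyl]vinyl}-3,5,7,3′,4′-penta-O-benzylcatechin
Product: 12 2,3-bis(benzyloxy)-6-[1-(penta-O-benzylcatechin-8-yl)vinyl]phenol
Conditions: Pd(PPh3)4 (5 mol %), morpholine, THF, rt
Reagents that add atoms: none
Why: Tsuji–Trost deallylation; zerovalent palladium ionises the aryl allyl ether to an allyl complex and the phenoxide, morpholine traps the allyl group, and the neutral conditions spare the acid-sensitive 1,1-diarylethene and the benzyl ethers.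

Step 10
Reactants: 13 caffeic acid
Product: 14 benzyl (E)-3-[3,4-bis(benzyloxy)phenyl]prop-2-enoate
Conditions: BnBr (3.3 equiv), K2CO3, DMF, 60 °C
Reagents that add atoms: benzyl bromide, BrCc1ccccc1
Why: Williamson etherification of both phenols and O-alkylation of the carboxylate in one operation; the E alkene is untouched.

Step 11
Reactants: 14 benzyl (E)-3-[3,4-bis(benzyloxy)phenyl]prop-2-enoate
Product: 15 (E)-3-[3,4-bis(benzyloxy)phenyl]prop-2-en-1-ol
Conditions: i-Bu2AlH (2.5 equiv), CH2Cl2, −78 → 0 °C; aq. potassium sodium tartrate (KNaC4H4O6)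
Reagents that add atoms: none
Why: 1,2-Reduction of an α,β-unsaturated ester to the allylic alcohol by an aluminium hydride, which does not reduce the conjugated alkene.

Step 12
Reactants: 15 (E)-3-[3,4-bis(benzyloxy)phenyl]prop-2-en-1-ol
Product: 16 (E)-3-[3,4-bis(benzyloxy)phenyl]allyl methyl carbonate
Conditions: ClCO2Me, pyridine, CH2Cl2, 0 °C
Reagents that add atoms: methyl chloroformate, COC(=O)Cl
Why: Acylation of a primary alcohol; the carbonate is the leaving group that makes the later allylic substitution irreversible by loss of CO2.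

Step 13
Reactants: 12 2,3-bis(benzyloxy)-6-[1-(penta-O-benzylcatechin-8-yl)vinyl]phenol; 16 (E)-3-[3,4-bis(benzyloxy)phenyl]allyl methyl carbonate
Product: 18 8-{1-[3,4-bis(benzyloxy)-2-{[(1S)-1-(3,4-bis(benzyloxy)phenyl)prop-2-en-1-yl]oxy}phenyl]vinyl}-3,5,7,3′,4′-penta-O-benzylcatechin, via lithium 2,3-bis(benzyloxy)-6-[1-(penta-O-benzylcatechin-8-yl)vinyl]phenoxide 17 (not isolated)
Conditions: 12, LiN(SiMe3)2 (1.0 equiv), THF, 0 °C; then 16 (1.5 equiv), [Ir(cod)Cl]2 (2.5 mol %), (Sa,Sc,Sc)-O,O′-(1,1′-binaphthyl-2,2′-diyl) N,N-bis(1-phenylethyl)phosphoramidite (5 mol %, preactivated with n-PrNH2, volatiles removed), THF, rt → 40 °C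
Reagents that add atoms: none
Why: Iridium-catalysed asymmetric allylic etherification; the cyclometalated iridium–phosphoramidite complex ionises the carbonate to an allyl complex, the phenoxide attacks the aryl-substituted terminus on the face fixed by the ligand to give the branched ether with C2 as (S), and loss of CO2 and methoxide prevents reversal; the catechin centres are too remote to bias the outcome.

Step 14
Reactants: 18 8-{1-[3,4-bis(benzyloxy)-2-{[(1S)-1-(3,4-bis(benzyloxy)phenyl)prop-2-en-1-yl]oxy}phenyl]vinyl}-3,5,7,3′,4′-penta-O-benzylcatechin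
Product: 19 (2S)-7,8-bis(benzyloxy)-2-[3,4-bis(benzyloxy)phenyl]-4-(penta-O-benzylcatechin-8-yl)-2H-chromene
Conditions: second-generation Grubbs catalyst (H2IMes)(PCy3)Cl2Ru=CHPh (10 mol %, two portions), 1,4-benzoquinone (20 mol %), toluene (0.005 M), 60 °C, Ar sparge, dark
Reagents that add atoms: none
Why: Ring-closing olefin metathesis by the metal carbene/metallacyclobutane mechanism: the ruthenium benzylidene exchanges with the monosubstituted vinyl group on C2 to give an alkylidene at C3, this adds across the 1,1-diarylethene to a ruthenacyclobutane in which C3 is bonded to C4 and ruthenium to the terminal CH2, and cycloreversion releases the C3=C4 alkene and Ru=CH2, whose methylene leaves as ethene. The closest known reaction type is the metathesis closure of 2-vinylaryl and 2-(alk-1-en-2-yl)aryl allyl ethers to 2H-chromenes and flav-3-enes. Ring C closes as a six-membered ring by intramolecular metathesis of a 1,7-diene, with C3=C4 the only bond formed. No stereocentre is created; C2 is not part of any bond made or broken and keeps the (S) configuration from step 13. The step needs site-selective initiation, ring closure in preference to intermolecular coupling, and no alkene migration or chromene ring opening. Initiation is directed to the vinyl group because the 1,1-diarylethene, twisted by the two ortho oxygens of the catechinyl ring, is closed to the bulky benzylidene yet still offers an unhindered CH2 terminus to the tethered alkylidene. High dilution and removal of ethene favour closure, and benzoquinone intercepts ruthenium hydrides that would shift the allylic ether double bond. Working at 60 °C in the dark should keep the 2H-chromene from opening electrocyclically to a quinone methide, which would scramble C2.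

Step 15
Reactants: 19 (2S)-7,8-bis(benzyloxy)-2-[3,4-bis(benzyloxy)phenyl]-4-(penta-O-benzylcatechin-8-yl)-2H-chromene
Product: 21 (2R,3S,4S)-7,8-bis(benzyloxy)-2-[3,4-bis(benzyloxy)phenyl]-4-(penta-O-benzylcatechin-8-yl)chroman-3-ol, via C3 alkylborane 20 (not isolated)
Conditions: BH3·SMe2 (4 equiv), THF, 0 °C → rt; then aq. NaOH, 30% H2O2, 0 °C → rt
Reagents that add atoms: hydrogen peroxide, OO
Why: Hydroboration–oxidation; boron goes to C3 because C4 carries two aryl groups, boron and hydrogen add syn from the face opposite the C2 aryl group, and oxidation with retention gives C3–OH trans to that aryl and C4–H cis to the hydroxyl, so the catechinyl group ends cis to the C2 aryl group as in (2R,3S,4S).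

Step 16
Reactants: 21 (2R,3S,4S)-7,8-bis(benzyloxy)-2-[3,4-bis(benzyloxy)phenyl]-4-(penta-O-benzylcatechin-8-yl)chroman-3-ol
Product: 22 (2R,3S,4S)-2-(3,4-dihydroxyphenyl)-4-[(2R,3S)-2-(3,4-dihydroxyphenyl)-3,5,7-trihydroxychroman-8-yl]chromane-3,7,8-triol
Conditions: H2 (1 atm), Pd(OH)2/C, THF/MeOH, rt; filtration under Ar
Reagents that add atoms: none
Why: Catalytic hydrogenolysis of nine benzyl ethers under neutral conditions; the cyclic C2–O1 ether and the C4–C8 bond are cleaved much more slowly than O-benzyl groups, so the reaction is stopped when hydrogen uptake ends, and no stereocentre is affected.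

## Compound list

1 | (+)-catechin, (2R,3S)-2-(3,4-dihydroxyphenyl)chromane-3,5,7-triol | Oc1cc(O)c2c(c1)O[C@H](c1ccc(O)c(O)c1)[C@@H](O)C2 | starting material
2 | 5,7,3′,4′-tetra-O-benzyl-(+)-catechin | c5ccccc5COc1cc(OCc5ccccc5)c2c(c1)O[C@H](c1ccc(OCc5ccccc5)c(OCc5ccccc5)c1)[C@@H](O)C2 | intermediate
3 | 8-bromo-5,7,3′,4′-tetra-O-benzyl-(+)-catechin | c5ccccc5COc1cc(OCc5ccccc5)c2c(c1Br)O[C@H](c1ccc(OCc5ccccc5)c(OCc5ccccc5)c1)[C@@H](O)C2 | intermediate
4 | 8-bromo-3,5,7,3′,4′-penta-O-benzyl-(+)-catechin | c5ccccc5COc1cc(OCc5ccccc5)c2c(c1Br)O[C@H](c1ccc(OCc5ccccc5)c(OCc5ccccc5)c1)[C@@H](OCc5ccccc5)C2 | intermediate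
5 | 2,3,4-trihydroxybenzaldehyde | O=Cc1ccc(O)c(O)c1O | starting material
6 | 3,4-bis(benzyloxy)-2-hydroxybenzaldehyde | O=Cc1ccc(OCc5ccccc5)c(OCc5ccccc5)c1O | intermediate
7 | 2-(allyloxy)-3,4-bis(benzyloxy)benzaldehyde | O=Cc1ccc(OCc5ccccc5)c(OCc5ccccc5)c1OCC=C | intermediate
8 | 8-lithio-3,5,7,3′,4′-penta-O-benzylcatechin | c5ccccc5COc1cc(OCc5ccccc5)c2c(c1[Li])O[C@H](c1ccc(OCc5ccccc5)c(OCc5ccccc5)c1)[C@@H](OCc5ccccc5)C2 | intermediate
9 | [2-(allyloxy)-3,4-bis(benzyloxy)phenyl](penta-O-benzylcatechin-8-yl)methanol, both carbinol epimers | C=CCOc1c(OCc5ccccc5)c(OCc5ccccc5)ccc1C(O)c1c(OCc5ccccc5)cc(OCc5ccccc5)c2c1O[C@H](c1ccc(OCc5ccccc5)c(OCc5ccccc5)c1)[C@@H](OCc5ccccc5)C2 | intermediate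
10 | [2-(allyloxy)-3,4-bis(benzyloxy)phenyl](penta-O-benzylcatechin-8-yl)methanone | C=CCOc1c(OCc5ccccc5)c(OCc5ccccc5)ccc1C(=O)c1c(OCc5ccccc5)cc(OCc5ccccc5)c2c1O[C@H](c1ccc(OCc5ccccc5)c(OCc5ccccc5)c1)[C@@H](OCc5ccccc5)C2 | intermediate
11 | 8-{1-[2-(allyloxy)-3,4-bis(benzyloxy)phenyl]vinyl}-3,5,7,3′,4′-penta-O-benzylcatechin | C=CCOc1c(OCc5ccccc5)c(OCc5ccccc5)ccc1C(=C)c1c(OCc5ccccc5)cc(OCc5ccccc5)c2c1O[C@H](c1ccc(OCc5ccccc5)c(OCc5ccccc5)c1)[C@@H](OCc5ccccc5)C2 | intermediate
12 | 2,3-bis(benzyloxy)-6-[1-(penta-O-benzylcatechin-8-yl)vinyl]phenol | Oc1c(OCc5ccccc5)c(OCc5ccccc5)ccc1C(=C)c1c(OCc5ccccc5)cc(OCc5ccccc5)c2c1O[C@H](c1ccc(OCc5ccccc5)c(OCc5ccccc5)c1)[C@@H](OCc5ccccc5)C2 | intermediate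
13 | caffeic acid | OC(=O)/C=C/c1ccc(O)c(O)c1 | starting material
14 | benzyl (E)-3-[3,4-bis(benzyloxy)phenyl]prop-2-enoate | O=C(OCc5ccccc5)/C=C/c1ccc(OCc5ccccc5)c(OCc5ccccc5)c1 | intermediate
15 | (E)-3-[3,4-bis(benzyloxy)phenyl]prop-2-en-1-ol | OC/C=C/c1ccc(OCc5ccccc5)c(OCc5ccccc5)c1 | intermediate
16 | (E)-3-[3,4-bis(benzyloxy)phenyl]allyl methyl carbonate | COC(=O)OC/C=C/c1ccc(OCc5ccccc5)c(OCc5ccccc5)c1 | intermediate
17 | lithium 2,3-bis(benzyloxy)-6-[1-(penta-O-benzylcatechin-8-yl)vinyl]phenoxide | [Li+].[O-]c1c(OCc5ccccc5)c(OCc5ccccc5)ccc1C(=C)c1c(OCc5ccccc5)cc(OCc5ccccc5)c2c1O[C@H](c1ccc(OCc5ccccc5)c(OCc5ccccc5)c1)[C@@H](OCc5ccccc5)C2 | intermediate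
18 | (S)-1-[3,4-bis(benzyloxy)phenyl]allyl ether of 12, the metathesis precursor | C=C[C@H](Oc3c(OCc5ccccc5)c(OCc5ccccc5)ccc3C(=C)c3c(OCc5ccccc5)cc(OCc5ccccc5)c4c3O[C@H](c3ccc(OCc5ccccc5)c(OCc5ccccc5)c3)[C@@H](OCc5ccccc5)C4)c6ccc(OCc5ccccc5)c(OCc5ccccc5)c6 | intermediate
19 | (2S)-7,8-bis(benzyloxy)-2-[3,4-bis(benzyloxy)phenyl]-4-(penta-O-benzylcatechin-8-yl)-2H-chromene | c5ccccc5COc1ccc([C@H]2Oc3c(ccc(OCc5ccccc5)c3OCc5ccccc5)C(c3c(OCc5ccccc5)cc(OCc5ccccc5)c4c3O[C@H](c3ccc(OCc5ccccc5)c(OCc5ccccc5)c3)[C@@H](OCc5ccccc5)C4)=C2)cc1OCc5ccccc5 | intermediate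
20 | C3 alkylborane of 19 (BH2 on C3 trans to the C2 aryl group, C4–H cis to boron) | c5ccccc5COc1ccc([C@H]2Oc3c(ccc(OCc5ccccc5)c3OCc5ccccc5)[C@@H](c3c(OCc5ccccc5)cc(OCc5ccccc5)c4c3O[C@H](c3ccc(OCc5ccccc5)c(OCc5ccccc5)c3)[C@@H](OCc5ccccc5)C4)[C@@H]2B)cc1OCc5ccccc5 | intermediate
21 | nona-O-benzyl ether of the target, (2R,3S,4S)-7,8-bis(benzyloxy)-2-[3,4-bis(benzyloxy)phenyl]-4-(penta-O-benzylcatechin-8-yl)chroman-3-ol | c5ccccc5COc1ccc([C@H]2Oc3c(ccc(OCc5ccccc5)c3OCc5ccccc5)[C@@H](c3c(OCc5ccccc5)cc(OCc5ccccc5)c4c3O[C@H](c3ccc(OCc5ccccc5)c(OCc5ccccc5)c3)[C@@H](OCc5ccccc5)C4)[C@@H]2O)cc1OCc5ccccc5 | intermediate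
22 | CNP0231186.1, (2R,3S,4S)-2-(3,4-dihydroxyphenyl)-4-[(2R,3S)-2-(3,4-dihydroxyphenyl)-3,5,7-trihydroxychroman-8-yl]chromane-3,7,8-triol | Oc1ccc([C@H]2Oc3c(ccc(O)c3O)[C@@H](c3c(O)cc(O)c4c3O[C@H](c3ccc(O)c(O)c3)[C@@H](O)C4)[C@@H]2O)cc1O | target

## Step count and least certain steps

Total: 16 steps. Longest linear sequence: 11 steps (1, 2, 3, 6, 7, 8, 9, 13, 14, 15, 16).

**Step 14 (key step).** The most likely failure is that the tethered alkylidene does not engage the 1,1-diarylethene because the doubly ortho-substituted catechinyl group crowds the metallacycle. The catalyst then decays and ruthenium hydrides shift the allylic ether double bond. A second failure is thermal ring opening of the chromene with loss of configuration at C2. The fallback sets out from 6, 16 and 2 and comes back to the route at 22; it no longer places the catechinyl group on the alkene. Methylenation of 6 with Ph3P=CH2 (from Ph3PCH3Br and KOt-Bu, THF) would give 2,3-bis(benzyloxy)-6-vinylphenol F1. Its lithium phenoxide and 16 under the conditions of step 13 would give the (S)-1-[3,4-bis(benzyloxy)phenyl]allyl ether F2. Second-generation Grubbs catalyst in CH2Cl2 at 40 °C would close the unhindered flav-3-ene F3, a closure well inside known practice. OsO4 (catalytic) with N-methylmorpholine N-oxide would add two hydroxyls anti to the C2 aryl group to give the 2,3-trans-3,4-cis diol F4. BF3·OEt2 in CH2Cl2 at −78 → 0 °C with an excess of 2 would ionise the benzylic C4 hydroxyl and let catechin C8 attack the cation anti to the C3 hydroxyl, giving the octa-O-benzyl dimer F5. Hydrogenolysis as in step 16 would then give 22. The price is that C8 versus C6 selectivity and the 3,4-trans outcome then rest on substrate preference instead of on the bromide position and the ring.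

**Step 13.** The phenoxide 17 is flanked by a benzyloxy group and the bulky 1-arylvinyl group. Slow attack would allow the allyl complex to give the linear ether, and reversible ionisation of the electron-rich product would erode the configuration at C2; the minor C2 epimer would be a diastereomer of 18. The fallback sets out from 6, 16 and 4 and comes back at 18; it makes the ether before the bulky group is attached. The lithium phenoxide of 6 and 16 under the same iridium catalyst would give (S)-2-{[1-(3,4-bis(benzyloxy)phenyl)allyl]oxy}-3,4-bis(benzyloxy)benzaldehyde F6. Addition of 8 (from 4 and n-BuLi) at −78 °C would give the carbinol F7. Dess–Martin periodinane with pyridine would give the ketone F8, and Cp2TiMe2 at no more than 70 °C would give 18. The cost is that the allylic ether centre must then survive three further steps.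

**Step 15.** The catechinyl group stands perpendicular to the alkene and shields both faces at C4, so addition may be slow and the facial preference set by the C2 aryl group may be weakened. The C3 borane 20 is also β to O1 and could eliminate with ring opening if warmed.

**Step 8.** The ketone 10 is deactivated by three ortho oxygens and is hindered, so methylene transfer may be too slow and the titanium carbene may instead engage the allyl group. The fallback sets out from 10 and comes back at 11, replacing carbonyl olefination by addition and elimination. MeLi in THF at −78 → 0 °C would give the tertiary alcohol 1-[2-(allyloxy)-3,4-bis(benzyloxy)phenyl]-1-(penta-O-benzylcatechin-8-yl)ethanol F9, and MsCl with Et3N at 0 °C would eliminate it through the highly stabilised tertiary benzylic position to give 11.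

**Step 4.** Over-benzylation at the chelated 2-hydroxyl or incomplete reaction at the flanked 3-hydroxyl would give mixtures. The fallback sets out from 5 and comes back at 6, relying on chelation-controlled cleavage instead of selective alkylation. Exhaustive benzylation (BnBr, K2CO3, DMF, 60 °C) would give 2,3,4-tris(benzyloxy)benzaldehyde F10, and MgBr2·OEt2 in toluene/Et2O at reflux would remove only the benzyl group ortho to the formyl group through a six-membered magnesium chelate, giving 6.

## Further compounds

F1 | step 14 | 2,3-bis(benzyloxy)-6-vinylphenol | C=Cc1ccc(OCc5ccccc5)c(OCc5ccccc5)c1O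
F2 | step 14 | (S)-1-[3,4-bis(benzyloxy)phenyl]allyl 2,3-bis(benzyloxy)-6-vinylphenyl ether | C=C[C@H](Oc3c(OCc5ccccc5)c(OCc5ccccc5)ccc3C=C)c6ccc(OCc5ccccc5)c(OCc5ccccc5)c6
F3 | step 14 | (2S)-7,8-bis(benzyloxy)-2-[3,4-bis(benzyloxy)phenyl]-2H-chromene | c5ccccc5COc1ccc([C@H]2Oc3c(ccc(OCc5ccccc5)c3OCc5ccccc5)C=C2)cc1OCc5ccccc5
F4 | step 14 | (2R,3S,4S)-7,8-bis(benzyloxy)-2-[3,4-bis(benzyloxy)phenyl]chromane-3,4-diol | c5ccccc5COc1ccc([C@H]2Oc3c(ccc(OCc5ccccc5)c3OCc5ccccc5)[C@H](O)[C@@H]2O)cc1OCc5ccccc5
F5 | step 14 | octa-O-benzyl ether of the target with both C3 hydroxyls free | c5ccccc5COc1ccc([C@H]2Oc3c(ccc(OCc5ccccc5)c3OCc5ccccc5)[C@@H](c3c(OCc5ccccc5)cc(OCc5ccccc5)c4c3O[C@H](c3ccc(OCc5ccccc5)c(OCc5ccccc5)c3)[C@@H](O)C4)[C@@H]2O)cc1OCc5ccccc5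
F6 | step 13 | (S)-2-{[1-(3,4-bis(benzyloxy)phenyl)allyl]oxy}-3,4-bis(benzyloxy)benzaldehyde | C=C[C@H](Oc3c(OCc5ccccc5)c(OCc5ccccc5)ccc3C=O)c6ccc(OCc5ccccc5)c(OCc5ccccc5)c6
F7 | step 13 | [3,4-bis(benzyloxy)-2-{[(1S)-1-(3,4-bis(benzyloxy)phenyl)allyl]oxy}phenyl](penta-O-benzylcatechin-8-yl)methanol, both carbinol epimers | C=C[C@H](Oc3c(OCc5ccccc5)c(OCc5ccccc5)ccc3C(O)c3c(OCc5ccccc5)cc(OCc5ccccc5)c4c3O[C@H](c3ccc(OCc5ccccc5)c(OCc5ccccc5)c3)[C@@H](OCc5ccccc5)C4)c6ccc(OCc5ccccc5)c(OCc5ccccc5)c6
F8 | step 13 | [3,4-bis(benzyloxy)-2-{[(1S)-1-(3,4-bis(benzyloxy)phenyl)allyl]oxy}phenyl](penta-O-benzylcatechin-8-yl)methanone | C=C[C@H](Oc3c(OCc5ccccc5)c(OCc5ccccc5)ccc3C(=O)c3c(OCc5ccccc5)cc(OCc5ccccc5)c4c3O[C@H](c3ccc(OCc5ccccc5)c(OCc5ccccc5)c3)[C@@H](OCc5ccccc5)C4)c6ccc(OCc5ccccc5)c(OCc5ccccc5)c6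
F9 | step 8 | 1-[2-(allyloxy)-3,4-bis(benzyloxy)phenyl]-1-(penta-O-benzylcatechin-8-yl)ethanol, both epimers | C=CCOc1c(OCc5ccccc5)c(OCc5ccccc5)ccc1C(C)(O)c1c(OCc5ccccc5)cc(OCc5ccccc5)c2c1O[C@H](c1ccc(OCc5ccccc5)c(OCc5ccccc5)c1)[C@@H](OCc5ccccc5)C2
F10 | step 4 | 2,3,4-tris(benzyloxy)benzaldehyde | O=Cc1ccc(OCc5ccccc5)c(OCc5ccccc5)c1OCc5ccccc5
A1 | alternative 1 | nona-O-benzyl ether of the target with the upper C3 oxygen as its tert-butyldimethylsilyl ether | c5ccccc5COc1ccc([C@H]2Oc3c(ccc(OCc5ccccc5)c3OCc5ccccc5)[C@@H](c3c(OCc5ccccc5)cc(OCc5ccccc5)c4c3O[C@H](c3ccc(OCc5ccccc5)c(OCc5ccccc5)c3)[C@@H](OCc5ccccc5)C4)[C@@H]2O[Si](C)(C)C(C)(C)C)cc1OCc5ccccc5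
A2 | alternative 1 | open-chain 1-[3,4-bis(benzyloxy)phenyl]-3-[3,4-bis(benzyloxy)-2-bromophenyl]-3-(penta-O-benzylcatechin-8-yl)-2-(tert-butyldimethylsilyloxy)propan-1-ol with the target configuration at all three chain carbons | c5ccccc5COc1ccc([C@@H](O)[C@@H](O[Si](C)(C)C(C)(C)C)[C@@H](c3ccc(OCc5ccccc5)c(OCc5ccccc5)c3Br)c3c(OCc5ccccc5)cc(OCc5ccccc5)c4c3O[C@H](c3ccc(OCc5ccccc5)c(OCc5ccccc5)c3)[C@@H](OCc5ccccc5)C4)cc1OCc5ccccc5
A3 | alternative 2 | 7,8-bis(benzyloxy)-4-(penta-O-benzylcatechin-8-yl)-3,4-dihydrocoumarin | O=C1C[C@H](c3c(OCc5ccccc5)cc(OCc5ccccc5)c4c3O[C@H](c3ccc(OCc5ccccc5)c(OCc5ccccc5)c3)[C@@H](OCc5ccccc5)C4)c2ccc(OCc5ccccc5)c(OCc5ccccc5)c2O1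
A4 | alternative 2 | 6,7-bis(benzyloxy)-3-(penta-O-benzylcatechin-8-yl)indan-1-one | O=C1C[C@H](c3c(OCc5ccccc5)cc(OCc5ccccc5)c4c3O[C@H](c3ccc(OCc5ccccc5)c(OCc5ccccc5)c3)[C@@H](OCc5ccccc5)C4)c2ccc(OCc5ccccc5)c(OCc5ccccc5)c12
A5 | alternative 3 | 3,7,8-tris(benzyloxy)-4-(penta-O-benzylcatechin-8-yl)chroman-2-ol, one anomer | O[C@H]2Oc3c(ccc(OCc5ccccc5)c3OCc5ccccc5)[C@@H](c3c(OCc5ccccc5)cc(OCc5ccccc5)c4c3O[C@H](c3ccc(OCc5ccccc5)c(OCc5ccccc5)c3)[C@@H](OCc5ccccc5)C4)[C@@H]2OCc5ccccc5
A6 | alternative 3 | [3,4-bis(benzyloxy)-2-hydroxyphenyl](penta-O-benzylcatechin-8-yl)methanol | Oc1c(OCc5ccccc5)c(OCc5ccccc5)ccc1C(O)c1c(OCc5ccccc5)cc(OCc5ccccc5)c2c1O[C@H](c1ccc(OCc5ccccc5)c(OCc5ccccc5)c1)[C@@H](OCc5ccccc5)C2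
A7 | alternative 3 | 2,3-bis(benzyloxy)-6-[(penta-O-benzylcatechin-8-yl)methylene]cyclohexa-2,4-dien-1-one, the ortho-quinone methide | O=C1C(OCc5ccccc5)=C(OCc5ccccc5)C=CC1=Cc1c(OCc5ccccc5)cc(OCc5ccccc5)c2c1O[C@H](c1ccc(OCc5ccccc5)c(OCc5ccccc5)c1)[C@@H](OCc5ccccc5)C2
A8 | alternative 3 | benzyloxyacetaldehyde | O=CCOCc1ccccc1
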